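Ring A is not carried through the synthesis but annulated last onto a finished 4-pyranone. The disconnection uses the adjacent oxygens on C6 and C7 of ring A and the C4a=C8a bond shared with the pyranone ring: C6 is traced back to a ketene carbon, C7 to the methoxy-bearing terminus of an enol ether, and the heterocycle holds the central alkene cis. The precursor is a 6-(arylethyl)-4-pyranone carrying a diazoacetyl group at C3 and an (E)-2-methoxyvinyl group at C2. Irradiation should trigger Wolff rearrangement (C4a–C5) and 6π ring closure (C6–C7), giving the 6-hydroxy-7-methoxychromone in one operation; O-methylation and debenzylation finish the route.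

Key step: step 8

Remark: 3-(benzyloxy)-4-methoxybenzaldehyde is taken as a purchasable starting material (otherwise one benzylation from isovanillin); the C3 carboxyl is carried as an allyl ester and activated from its sodium salt, so that neither acid nor hydroxide meets the enol ether or the pyranone, and Me3SiCHN2 replaces diazomethane.

Step 1
Reactants: 1 3-(benzyloxy)-4-methoxybenzaldehyde
Product: 2 [3-(benzyloxy)-4-methoxyphenyl]methanol
Conditions: NaBH4, MeOH–THF, 0 °C
Reagents that add atoms: none
Why: Borohydride reduction of the aryl aldehyde is chemoselective and leaves both aryl ethers untouched.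

Step 2
Reactants: 2 [3-(benzyloxy)-4-methoxyphenyl]methanol
Product: 3 2-(benzyloxy)-4-(bromomethyl)-1-methoxybenzene
Conditions: PBr3 (0.4 equiv), CH2Cl2, 0 °C; used crude
Reagents that add atoms: phosphorus tribromide, BrP(Br)Br
Why: The electron-rich benzylic alcohol is converted into the bromide through its phosphite ester and bromide displacement (nucleophilic substitution), with no acid strong enough to cleave the ethers.

Step 3
Reactants: 4 2,2,6-trimethyl-4H-1,3-dioxin-4-one; 3 2-(benzyloxy)-4-(bromomethyl)-1-methoxybenzene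
Product: 6 6-{2-[3-(benzyloxy)-4-methoxyphenyl]ethyl}-2,2-dimethyl-4H-1,3-dioxin-4-one, via lithium dienolate 5 (not isolated)
Conditions: LiN(iPr)2, THF, −78 °C; DMPU; then 3, −78 to −30 °C
Reagents that add atoms: none
Why: Deprotonation of the 6-methyl group gives the extended dienolate 5, which a reactive benzylic bromide alkylates at the exocyclic γ-carbon in the presence of DMPU (vinylogous enolate alkylation), the usual entry to 6-(2-arylethyl)dioxinones.

Step 4
Reactants: 6 6-{2-[3-(benzyloxy)-4-methoxyphenyl]ethyl}-2,2-dimethyl-4H-1,3-dioxin-4-one; 7 prop-2-en-1-yl 3-oxobutanoate (allyl acetoacetate)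
Product: 10 prop-2-en-1-yl 6-{2-[3-(benzyloxy)-4-methoxyphenyl]ethyl}-2-methyl-4-oxo-4H-pyran-3-carboxylate, via acylketene 8 (not isolated), via triketo ester 9 (not isolated)
Conditions: 7 (3 equiv), toluene, 110 °C; then TsOH·H2O (10 mol %), 4 Å molecular sieves, 80 °C
Reagents that add atoms: none
Why: Retro-hetero-Diels–Alder loss of acetone gives acylketene 8, which C-acylates the enol of the β-keto ester as diketene and dioxinones do with 1,3-dicarbonyl compounds, and acid then cyclodehydrates the 1,3,5-tricarbonyl array of 9 to the 4-pyranone with the ester at C3 next to the methyl group.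

Step 5
Reactants: 10 prop-2-en-1-yl 6-{2-[3-(benzyloxy)-4-methoxyphenyl]ethyl}-2-methyl-4-oxo-4H-pyran-3-carboxylate; 11 trimethyl orthoformate
Product: 13 prop-2-en-1-yl 6-{2-[3-(benzyloxy)-4-methoxyphenyl]ethyl}-2-[(E)-2-methoxyethenyl]-4-oxo-4H-pyran-3-carboxylate, via acetal 12 (not isolated)
Conditions: 11 (4 equiv), Me3SiOTf (3.2 equiv), iPr2NEt (3.5 equiv), CH2Cl2, −78 to 0 °C; then 25 °C; NaHCO3 work-up
Reagents that add atoms: none
Why: Me3SiOTf silylates the pyranone carbonyl and iPr2NEt removes a proton from the doubly activated 2-methyl group, so that the methylenepyran adds to the dimethoxycarbenium ion from 11 (Mukaiyama-type orthoester alkylation, as methylpyrylium salts undergo in orthoester condensations), after which the same reagent pair eliminates methanol from acetal 12 to the conjugated and thermodynamically preferred E enol ether.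

Step 6
Reactants: 13 prop-2-en-1-yl 6-{2-[3-(benzyloxy)-4-methoxyphenyl]ethyl}-2-[(E)-2-methoxyethenyl]-4-oxo-4H-pyran-3-carboxylate
Product: 14 sodium 6-{2-[3-(benzyloxy)-4-methoxyphenyl]ethyl}-2-[(E)-2-methoxyethenyl]-4-oxo-4H-pyran-3-carboxylate
Conditions: Pd(PPh3)4 (3 mol %), sodium 2-ethylhexanoate (1.05 equiv), EtOAc–CH2Cl2, 20 °C; salt filtered and dried cold
Reagents that add atoms: sodium 2-ethylhexanoate, CCCCC(CC)C(=O)[O-].[Na+]
Why: Zerovalent palladium ionises the allyl ester to a π-allyl complex that 2-ethylhexanoate captures (Tsuji–Trost deallylation), so the carboxylate is released as its sodium salt under neutral conditions that spare the enol ether, the pyranone and the benzyl ether.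

Step 7
Reactants: 14 sodium 6-{2-[3-(benzyloxy)-4-methoxyphenyl]ethyl}-2-[(E)-2-methoxyethenyl]-4-oxo-4H-pyran-3-carboxylate
Product: 16 6-{2-[3-(benzyloxy)-4-methoxyphenyl]ethyl}-3-(diazoacetyl)-2-[(E)-2-methoxyethenyl]-4H-pyran-4-one, via acid chloride 15 (not isolated)
Conditions: (COCl)2 (1.2 equiv), CH2Cl2, 0 °C, then evaporation; Me3SiCHN2 (2.2 equiv), MeCN–THF, 0 °C, dark; product kept cold and used at once
Reagents that add atoms: (trimethylsilyl)diazomethane, C[Si](C)(C)C=[N+]=[N-]
Why: The sodium salt and oxalyl chloride give acid chloride 15 without forming HCl, and C-acylation of the silyl diazomethane with loss of the silyl group to chloride gives the diazoketone (Arndt–Eistert-type diazoketone synthesis).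

Step 8
Reactants: 16 6-{2-[3-(benzyloxy)-4-methoxyphenyl]ethyl}-3-(diazoacetyl)-2-[(E)-2-methoxyethenyl]-4H-pyran-4-one
Product: 19 2-{2-[3-(benzyloxy)-4-methoxyphenyl]ethyl}-6-hydroxy-7-methoxy-4H-chromen-4-one, via ketene 17 (not isolated), via dienone 18 (not isolated)
Conditions: hν (blue LEDs, 440–450 nm), dry degassed toluene (0.005 M), 20 °C; then 60 °C in the dark
Reagents that add atoms: none
Why: Proposed new method: excitation of the diazoketone, which prefers the s-Z conformation, expels N2 with concerted 1,2-shift of the pyranone carbon C4a to the diazo carbon (Wolff rearrangement, forming C4a–C5) to give ketene 17, whose triene C6=C5–C4a=C8a–C8=C7 closes by thermal disrotatory 6π electrocyclisation (C6–C7) to dienone 18, which enolises to phenol 19. The closest known chemistry is the photochemical Wolff rearrangement of unsaturated diazoketones followed by dienylketene electrocyclisation to phenols, which has not been run with the ring double bond of a 4-pyranone as the central alkene. Ring A, the only ring formed, closes in a six-electron electrocyclic mode, and the heterocycle locks the central C4a=C8a bond cis so that the two termini are always within reach. No stereocentre survives, because the sp3 C7 of 18 is erased on aromatisation, and the E enol ether keeps the methoxy group outward during closure. The selectivity needed is electrocyclisation over ketene capture by nucleophiles, (2+2) addition to the enol ether and carbene trapping by the C4 carbonyl; high dilution in a dry aprotic solvent, the ring-enforced s-cis triene and visible light that the pyranone chromophore does not absorb should secure it.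

Step 9
Reactants: 19 2-{2-[3-(benzyloxy)-4-methoxyphenyl]ethyl}-6-hydroxy-7-methoxy-4H-chromen-4-one
Product: 20 2-{2-[3-(benzyloxy)-4-methoxyphenyl]ethyl}-6,7-dimethoxy-4H-chromen-4-one
Conditions: MeI (3 equiv), K2CO3 (2 equiv), acetone, 50 °C
Reagents that add atoms: iodomethane, CI
Why: Williamson O-methylation of the only free phenol (C6–OH); the isovanillyl oxygen is still benzylated, so the two phenols stay differentiated.

Step 10
Reactants: 20 2-{2-[3-(benzyloxy)-4-methoxyphenyl]ethyl}-6,7-dimethoxy-4H-chromen-4-one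
Product: 21 2-[2-(3-hydroxy-4-methoxyphenyl)ethyl]-6,7-dimethoxy-4H-chromen-4-one
Conditions: H2 (1 atm), Pd/C (10 wt % Pd), EtOAc–MeOH, 20 °C
Reagents that add atoms: none
Why: Catalytic hydrogenolysis cleaves the benzyl aryl ether under neutral conditions at which the chromone C2=C3 bond is not reduced.

Compound list
1 | 3-(benzyloxy)-4-methoxybenzaldehyde | COc1ccc(C=O)cc1OCc1ccccc1 | starting material
2 | [3-(benzyloxy)-4-methoxyphenyl]methanol | COc1ccc(CO)cc1OCc1ccccc1 | intermediate
3 | 2-(benzyloxy)-4-(bromomethyl)-1-methoxybenzene | COc1ccc(CBr)cc1OCc1ccccc1 | intermediate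
4 | 2,2,6-trimethyl-4H-1,3-dioxin-4-one | CC1=CC(=O)OC(C)(C)O1 | starting material
5 | lithium 2,2-dimethyl-6-methylidene-6H-1,3-dioxin-4-olate | [Li+].C=C1C=C([O-])OC(C)(C)O1 | intermediate (not isolated)
6 | 6-{2-[3-(benzyloxy)-4-methoxyphenyl]ethyl}-2,2-dimethyl-4H-1,3-dioxin-4-one | CC1(C)OC(CCc2ccc(OC)c(OCc3ccccc3)c2)=CC(=O)O1 | intermediate
7 | prop-2-en-1-yl 3-oxobutanoate | CC(=O)CC(=O)OCC=C | starting material
8 | 5-[3-(benzyloxy)-4-methoxyphenyl]pent-1-ene-1,3-dione | O=C=CC(=O)CCc1ccc(OC)c(OCc2ccccc2)c1 | intermediate (not isolated)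
9 | prop-2-en-1-yl 2-acetyl-7-[3-(benzyloxy)-4-methoxyphenyl]-3,5-dioxoheptanoate | CC(=O)C(C(=O)OCC=C)C(=O)CC(=O)CCc1ccc(OC)c(OCc2ccccc2)c1 | intermediate (not isolated)
10 | prop-2-en-1-yl 6-{2-[3-(benzyloxy)-4-methoxyphenyl]ethyl}-2-methyl-4-oxo-4H-pyran-3-carboxylate | Cc1oc(CCc2ccc(OC)c(OCc3ccccc3)c2)cc(=O)c1C(=O)OCC=C | intermediate
11 | trimethyl orthoformate | COC(OC)OC | starting material
12 | prop-2-en-1-yl 6-{2-[3-(benzyloxy)-4-methoxyphenyl]ethyl}-2-(2,2-dimethoxyethyl)-4-oxo-4H-pyran-3-carboxylate | COC(OC)Cc1oc(CCc2ccc(OC)c(OCc3ccccc3)c2)cc(=O)c1C(=O)OCC=C | intermediate (not isolated)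
13 | prop-2-en-1-yl 6-{2-[3-(benzyloxy)-4-methoxyphenyl]ethyl}-2-[(E)-2-methoxyethenyl]-4-oxo-4H-pyran-3-carboxylate | CO/C=C/c1oc(CCc2ccc(OC)c(OCc3ccccc3)c2)cc(=O)c1C(=O)OCC=C | intermediate
14 | sodium 6-{2-[3-(benzyloxy)-4-methoxyphenyl]ethyl}-2-[(E)-2-methoxyethenyl]-4-oxo-4H-pyran-3-carboxylate | CO/C=C/c1oc(CCc2ccc(OC)c(OCc3ccccc3)c2)cc(=O)c1C(=O)[O-].[Na+] | intermediate
15 | 6-{2-[3-(benzyloxy)-4-methoxyphenyl]ethyl}-2-[(E)-2-methoxyethenyl]-4-oxo-4H-pyran-3-carbonyl chloride | CO/C=C/c1oc(CCc2ccc(OC)c(OCc3ccccc3)c2)cc(=O)c1C(=O)Cl | intermediate (not isolated)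
16 | 6-{2-[3-(benzyloxy)-4-methoxyphenyl]ethyl}-3-(diazoacetyl)-2-[(E)-2-methoxyethenyl]-4H-pyran-4-one | CO/C=C/c1oc(CCc2ccc(OC)c(OCc3ccccc3)c2)cc(=O)c1C(=O)C=[N+]=[N-] | intermediate
17 | 2-{6-{2-[3-(benzyloxy)-4-methoxyphenyl]ethyl}-2-[(E)-2-methoxyethenyl]-4-oxo-4H-pyran-3-yl}ethen-1-one | CO/C=C/c1oc(CCc2ccc(OC)c(OCc3ccccc3)c2)cc(=O)c1C=C=O | intermediate (not isolated)
18 | 2-{2-[3-(benzyloxy)-4-methoxyphenyl]ethyl}-7-methoxy-4H-chromene-4,6(7H)-dione (racemic at C7) | COC1C=C2OC(CCc3ccc(OC)c(OCc4ccccc4)c3)=CC(=O)C2=CC1=O | intermediate (not isolated)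
19 | 2-{2-[3-(benzyloxy)-4-methoxyphenyl]ethyl}-6-hydroxy-7-methoxy-4H-chromen-4-one | COc1cc2oc(CCc3ccc(OC)c(OCc4ccccc4)c3)cc(=O)c2cc1O | intermediate
20 | 2-{2-[3-(benzyloxy)-4-methoxyphenyl]ethyl}-6,7-dimethoxy-4H-chromen-4-one | COc1cc2oc(CCc3ccc(OC)c(OCc4ccccc4)c3)cc(=O)c2cc1OC | intermediate
21 | 2-[2-(3-hydroxy-4-methoxyphenyl)ethyl]-6,7-dimethoxy-4H-chromen-4-one | COc1ccc(CCc2cc(=O)c3cc(OC)c(OC)cc3o2)cc1O | target

Total step count: 10. Longest linear sequence: 10 steps (1 to 21).

Steps most likely to fail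

Step 8 (bears the label). The carbene may be trapped by the neighbouring C4 carbonyl oxygen or by the enol ether before the 1,2-shift. The ketene may also be intercepted by the phenol already formed, or the electrocyclisation may be slowed by photoisomerisation of the enol ether. The fallback sets out from 1 and returns at 21, using the established styrylchromone route. Commercial 1-(2-hydroxy-4,5-dimethoxyphenyl)ethanone is condensed with ethyl acetate (NaH, Claisen condensation) to 1-(2-hydroxy-4,5-dimethoxyphenyl)butane-1,3-dione F1, which is cyclodehydrated (HCl, AcOH) to 6,7-dimethoxy-2-methyl-4H-chromen-4-one F2. Condensation of the active methyl group of F2 with aldehyde 1 (NaOEt, EtOH) should give 2-{(E)-2-[3-(benzyloxy)-4-methoxyphenyl]ethenyl}-6,7-dimethoxy-4H-chromen-4-one F3. Hydrogenation of F3 over Pd/C saturates the styryl double bond and removes the benzyl group in the same operation, giving 21.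

Step 5. Enolisation may occur at the C6 side-chain methylene instead of the 2-methyl group, the activated intermediate may be attacked by a second molecule of the nucleophile (cyanine-type over-condensation), or elimination may stop short. The fallback sets out from 6 and 7 and returns at 13, carrying the C7–C8 unit in the keto ester instead of attaching it to the pyranone. Two-fold silylation of 7 (Et3N, Me3SiCl; then LiN(iPr)2, Me3SiCl) gives 1-(allyloxy)-1,3-bis(trimethylsilyloxy)buta-1,3-diene F4, which adds at its terminal carbon to 11 (Me3SiOTf catalyst, CH2Cl2, −78 °C) to give prop-2-en-1-yl 5,5-dimethoxy-3-oxopentanoate F5. Heating 6 with F5 in toluene at 110 °C should give, through acylketene 8, prop-2-en-1-yl 7-[3-(benzyloxy)-4-methoxyphenyl]-2-(3,3-dimethoxypropanoyl)-3,5-dioxoheptanoate F6. F6 is cyclodehydrated with pyridinium p-toluenesulfonate over molecular sieves to acetal 12, now isolated, and elimination with Me3SiOTf and iPr2NEt as in the second stage of step 5 gives 13.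

Step 6. Once the ester is cleaved, the carboxylate may add to the electrophilic terminus of the methoxyvinyl group and expel methoxide, closing a fused 2-pyranone. Traces of acid during handling could also hydrolyse the enol ether. The fallback sets out from 12 (isolated by quenching step 5 at 0 °C, or from the fallback above) and returns at 16, unmasking the enol ether only after the diazoketone is in place. Deallylation of 12 as in step 6 gives sodium 6-{2-[3-(benzyloxy)-4-methoxyphenyl]ethyl}-2-(2,2-dimethoxyethyl)-4-oxo-4H-pyran-3-carboxylate F7, in which the acetal offers the carboxylate no electrophile. Oxalyl chloride converts F7 into 6-{2-[3-(benzyloxy)-4-methoxyphenyl]ethyl}-2-(2,2-dimethoxyethyl)-4-oxo-4H-pyran-3-carbonyl chloride F8, and Me3SiCHN2 gives 6-{2-[3-(benzyloxy)-4-methoxyphenyl]ethyl}-3-(diazoacetyl)-2-(2,2-dimethoxyethyl)-4H-pyran-4-one F9. Base-induced β-elimination of methanol from F9 (KOtBu, THF, −40 to 0 °C) should then give 16.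

Further compounds
F1 | step 8 | 1-(2-hydroxy-4,5-dimethoxyphenyl)butane-1,3-dione | CC(=O)CC(=O)c1cc(OC)c(OC)cc1O
F2 | step 8 | 6,7-dimethoxy-2-methyl-4H-chromen-4-one | Cc1cc(=O)c2cc(OC)c(OC)cc2o1
F3 | step 8 | 2-{(E)-2-[3-(benzyloxy)-4-methoxyphenyl]ethenyl}-6,7-dimethoxy-4H-chromen-4-one | COc1ccc(/C=C/c2cc(=O)c3cc(OC)c(OC)cc3o2)cc1OCc1ccccc1
F4 | step 5 | 1-(allyloxy)-1,3-bis(trimethylsilyloxy)buta-1,3-diene | C=C(O[Si](C)(C)C)C=C(OCC=C)O[Si](C)(C)C
F5 | step 5 | prop-2-en-1-yl 5,5-dimethoxy-3-oxopentanoate | COC(OC)CC(=O)CC(=O)OCC=C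
F6 | step 5 | prop-2-en-1-yl 7-[3-(benzyloxy)-4-methoxyphenyl]-2-(3,3-dimethoxypropanoyl)-3,5-dioxoheptanoate | COC(OC)CC(=O)C(C(=O)OCC=C)C(=O)CC(=O)CCc1ccc(OC)c(OCc2ccccc2)c1
F7 | step 6 | sodium 6-{2-[3-(benzyloxy)-4-methoxyphenyl]ethyl}-2-(2,2-dimethoxyethyl)-4-oxo-4H-pyran-3-carboxylate | COC(OC)Cc1oc(CCc2ccc(OC)c(OCc3ccccc3)c2)cc(=O)c1C(=O)[O-].[Na+]
F8 | step 6 | 6-{2-[3-(benzyloxy)-4-methoxyphenyl]ethyl}-2-(2,2-dimethoxyethyl)-4-oxo-4H-pyran-3-carbonyl chloride | COC(OC)Cc1oc(CCc2ccc(OC)c(OCc3ccccc3)c2)cc(=O)c1C(=O)Cl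
F9 | step 6 | 6-{2-[3-(benzyloxy)-4-methoxyphenyl]ethyl}-3-(diazoacetyl)-2-(2,2-dimethoxyethyl)-4H-pyran-4-one | COC(OC)Cc1oc(CCc2ccc(OC)c(OCc3ccccc3)c2)cc(=O)c1C(=O)C=[N+]=[N-]
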